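Remark: compounds 1, 2 and 6 are taken to be purchasable; the target has no stereocentre, so no configuration has to be assigned anywhere in the route.

## Analysis of the target

Perlatolic acid 11 is a depside: two benzene rings joined by a single aryl ester, with no further ring and no stereocentre. Ring A, the acyl ring, is a 2-hydroxy-4-methoxy-6-pentylbenzoyl unit; ring B is a 2-hydroxy-6-pentylbenzoic acid whose oxygen at C4 carries the ring A acyl group. Three groups are sensitive: the ester between the rings, which hydroxide, alkoxides and amines cleave or exchange; the carboxyl of ring B, which loses carbon dioxide on heating because it has oxygen at the ortho and para positions; and the electron-rich phenolic rings, which are open to oxidants and electrophiles. The usual difficulty is the bookkeeping of four oxygens on two almost identical resorcinol rings (one methylated, one acylated, two free), which normally costs phenol protecting groups on both halves. The feature used here is that on both rings the free hydroxyl at C2 is ortho to a carbonyl-bearing C1 whose other ortho carbon, C6, carries the pentyl chain. Without the two C2 oxygens, each carbonyl (the depside ester on ring A, the carboxyl on ring B) has exactly one ortho C–H, so both hydroxyls can be planned as the last bonds made.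

## Retrosynthetic reasoning

The first cut removes the two aryl C–O bonds at C2 of ring A and C2 of ring B of 11 and leads to the dideoxy depside 9. In 9, named with lowest locants, these carbons are C6 of each ring. These are the only oxygens next to a carbonyl group. Taking them away removes every free phenol, both chelated hydroxyls and the decarboxylation-prone acid from every stage before the last step, so all intermediates up to 9 are ordinary benzoates. In the forward direction each carbonyl must deliver divalent ruthenium to its single free ortho C–H, and an oxidant must turn the C–metal bond into a C–O bond. The oxygens should arrive acylated, as in 10, and be uncovered on work-up. The reaction must prefer these two sites over C3 and C5 of ring B (next to the ester oxygen), over C3 and C5 of ring A (next to the methoxy group) and over the benzylic CH2 groups. Ruthenium is preferred to palladium because divalent palladium tends to metalate the ring on the heteroatom side of an aryl amide or ester.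

The carboxyl of 9 is traced back to the benzyl ester 8, and 8 is cut at the acyl C–O bond of the depside ester into acid 4 and phenol 7. This is the only bond joining the rings, so the cut is convergent. The ring B carboxyl must be masked during the acylation, otherwise it would be activated as well. Benzyl is chosen because hydrogenolysis removes it without touching the aryl ester, and it is removed before the last step because a benzyl ester would not survive hot acid and oxidant.

Phenol 7 is cut at the O–CH2 bond of its ester into hydroxy acid 5 and benzyl bromide 6. The forward reaction must alkylate the carboxylate and leave the phenol free for the acylation.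

Hydroxy acid 5 is traced back to acid 4 by the O–CH3 bond, so ring B is ring A without its methyl group and both halves come from one compound. The ether is cleaved on the free acid 4 and not on ester 3, so that a single ester hydrolysis serves both halves and the carboxyl is free for benzylation directly afterwards.

Acid 4 comes from ester 3 by hydrolysis, and 3 is cut at the bond between ring carbon C2 and the first carbon of the pentyl chain into aryl bromide 1 and boronic acid 2. The carboxyl, bromine and methoxy pattern is bought ready-made in 1, with the halogen where the chain belongs. The forward reaction is an sp2–sp3 cross-coupling that must outrun β-hydride elimination.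

## Alternatives that were turned down

Alternative 1: A resorcylate ring is built instead of bought. Ring B is cut at C1–C6 and C2–C3, giving dibenzyl malonate A2 and (E)-non-3-en-2-one A3. In the forward key step, sodium benzyloxide A10 would add the anion of A2 to the β-carbon of A3 (C1–C6), and the methyl ketone enolate would close onto one benzyl ester (C2–C3) to give the cyclohexanedione ester A1, benzyl 2,4-dioxo-6-pentylcyclohexane-1-carboxylate, as the racemic trans isomer. Halogenation and loss of hydrogen halide would then aromatise A1 to benzyl 2,4-dihydroxy-6-pentylbenzoate A4.
- For it: every oxygen is placed by the ring construction, the substitution pattern cannot come out wrong, the materials are cheap and each reaction is established. On certainty it is clearly stronger than the chosen last step.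
- Against it: it makes one ring per pass. Ring A needs a second pass, then selective methylation at O4, protection at O2 and ester cleavage to a decarboxylation-prone acid. The two stereocentres of A1 are made only to be destroyed. The halogen used for aromatisation can also attack the electron-rich ring. The depside coupling and a double deprotection still follow, so the count is well above that of the chosen route.
- Comparison: the chosen strategy offers seven steps from one aryl bromide with no phenol protection, at the price of an untested final reaction.

Alternative 2: Ring A is opened at C1–C6, leading to the open-chain aryl ester benzyl 2-hydroxy-6-pentyl-4-[(3,5,7-trioxododecanoyl)oxy]benzoate A6, whose phenol part is A4. In the forward key step, triethylamine A11 would enolise C2 of the chain, which adds to the C7 ketone; mild acid would then remove water and the ring would enolise to the arene. The product is benzyl 4-[(2,4-dihydroxy-6-pentylbenzoyl)oxy]-2-hydroxy-6-pentylbenzoate A5.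
- For it: it follows the polyketide logic of the natural product, makes ring A with the ester already in place and avoids coupling a hindered acid. On building carbon skeleton and oxygen pattern together it is stronger than the chosen route.
- Against it: C1 of A6 is an aryl ester, so its aryloxide is a good leaving group. The competing closures (C6 onto C1 to an acylphloroglucinol, or enol oxygen onto C1 to a pyrone) both expel ring B and destroy the depside bond. A5 must still be methylated at the ring A O4 under base, which threatens the ester, and then debenzylated. A6 itself requires A4 and a masked polyketone chain to acylate it.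
- Comparison: the chosen route carries only robust benzoates, needs no base near the depside ester and is shorter.

Alternative 3: Both bonds at the depside carbonyl carbon are cut, so that this carbon comes from carbon monoxide A9, ring A from 2-iodo-1,5-dimethoxy-3-pentylbenzene A8 and ring B from A4. In the forward key step, with Pd(OAc)2 A12, the diphosphine Xantphos A13 and A11 as base, zerovalent palladium would insert into the C–I bond of A8, A9 would insert to the acylpalladium, and the 4-phenoxide of A4 would capture it. The 2-hydroxyl of A4 is held by its hydrogen bond to the benzyl ester. The product is benzyl 4-[(2,4-dimethoxy-6-pentylbenzoyl)oxy]-2-hydroxy-6-pentylbenzoate A7.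
- For it: aryloxycarbonylation is an established reaction class, and the hindered ring A acid never has to be made or activated. On precedent this key step is stronger than the chosen one.
- Against it: the iodide of A8 lies between a methoxy and a pentyl group on an electron-rich ring, so oxidative addition and the crowded acyl transfer are slow. The phenol of A4 is a weak nucleophile, and at the temperature needed phenoxide can exchange the product ester. A7 carries a methyl ether at the ring A O2, so a selective demethylation next to the carbonyl is still needed before debenzylation. Both A8 and A4 must be prepared with their oxygens in place, and A9 is toxic.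
- Comparison: the chosen strategy offers a single building block for both rings, no late selective demethylation and a shorter sequence.

Key step: step 7

## Route

Abbreviations: TFA = trifluoroacetic acid, TFAA = trifluoroacetic anhydride, DCC = N,N'-dicyclohexylcarbodiimide, DMAP = 4-(dimethylamino)pyridine, dppf = 1,1'-bis(diphenylphosphino)ferrocene, DMF = N,N-dimethylformamide.

Step 1
Reactants: 1 methyl 2-bromo-4-methoxybenzoate; 2 pentylboronic acid
Product: 3 methyl 4-methoxy-2-pentylbenzoate
Conditions: PdCl2(dppf) (5 mol%), K2CO3, toluene/H2O, 90 °C
Reagents that add atoms: none
Why: B-alkyl Suzuki–Miyaura cross-coupling; the ortho ester makes the C–Br bond electron-poor and quick to add to zerovalent palladium, and the wide bite angle of dppf should speed reductive elimination of the aryl–alkyl pair ahead of β-hydride elimination.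

Step 2
Reactants: 3 methyl 4-methoxy-2-pentylbenzoate
Product: 4 4-methoxy-2-pentylbenzoic acid
Conditions: NaOH, MeOH/H2O, 65 °C; then aq. HCl
Reagents that add atoms: sodium hydroxide, [Na+].[OH-] (its oxygen becomes one carboxyl oxygen)
Why: Saponification (acyl substitution by hydroxide); the ortho pentyl group slows the addition but does not block it, and nothing else in 3 is base-sensitive.

Step 3
Reactants: 4 4-methoxy-2-pentylbenzoic acid (one portion)
Product: 5 4-hydroxy-2-pentylbenzoic acid
Conditions: BBr3 (3 equiv), CH2Cl2, −78 °C to rt; then H2O
Reagents that add atoms: none
Why: Lewis-acid cleavage of an aryl methyl ether: boron binds the ether oxygen and bromide attacks the methyl carbon (SN2), so the aryl C–O bond stays; the excess of BBr3 covers the carboxyl, which is set free again on aqueous work-up.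

Step 4
Reactants: 5 4-hydroxy-2-pentylbenzoic acid; 6 benzyl bromide
Product: 7 benzyl 4-hydroxy-2-pentylbenzoate
Conditions: KHCO3, DMF, rt to 40 °C
Reagents that add atoms: none
Why: SN2 O-alkylation of a carboxylate; hydrogencarbonate deprotonates the carboxylic acid but essentially not the far less acidic phenol, so with about one equivalent of 6 only the ester should form.

Step 5
Reactants: 4 4-methoxy-2-pentylbenzoic acid (second portion); 7 benzyl 4-hydroxy-2-pentylbenzoate
Product: 8 benzyl 4-[(4-methoxy-2-pentylbenzoyl)oxy]-2-pentylbenzoate
Conditions: DCC, DMAP (cat.), CH2Cl2, 0 °C to rt
Reagents that add atoms: none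
Why: Steglich esterification: the carbodiimide activates the acid and DMAP passes the acyl group to the phenol; 7 has one hydroxyl and a masked carboxyl, so only one ester can form.

Step 6
Reactants: 8 benzyl 4-[(4-methoxy-2-pentylbenzoyl)oxy]-2-pentylbenzoate
Product: 9 4-[(4-methoxy-2-pentylbenzoyl)oxy]-2-pentylbenzoic acid
Conditions: H2 (1 atm), Pd/C (10% Pd on carbon), EtOAc, rt
Reagents that add atoms: none
Why: Hydrogenolysis of the benzylic C–O bond of the benzyl ester; the depside ester has no benzylic C–O bond and the arenes are not reduced under these conditions.

Step 7
Reactants: 9 4-[(4-methoxy-2-pentylbenzoyl)oxy]-2-pentylbenzoic acid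
Product: 11 perlatolic acid (2-hydroxy-4-[(2-hydroxy-4-methoxy-6-pentylbenzoyl)oxy]-6-pentylbenzoic acid), via aryl bis(trifluoroacetate) 10 (not isolated)
Conditions: [RuCl2(p-cymene)]2 (5 mol%), PhI(OCOCF3)2 (3 equiv), TFA/TFAA (4:1), 60 °C; then H2O/THF, rt
Reagents that add atoms: [bis(trifluoroacetoxy)iodo]benzene, O=C(OI(OC(=O)C(F)(F)F)c1ccccc1)C(F)(F)F (its trifluoroacetate oxygens, which exchange with the solvent trifluoroacetic acid, OC(=O)C(F)(F)F, become the two phenolic oxygens)
Why: Proposed new method: a twofold ortho C–H oxygenation of a depside directed by two different carbonyl groups has not been shown; the closest known reaction type is the ortho-hydroxylation of simple alkyl benzoates, aryl ketones and benzamides with [RuCl2(p-cymene)]2 and K2S2O8 or PhI(OCOCF3)2 in TFA/TFAA, and of benzoic acids with Pd(OAc)2. Chloride–trifluoroacetate exchange should give Ru(OCOCF3)2(p-cymene), a divalent ruthenium species that binds the depside carbonyl oxygen of ring A (made a better donor by the para methoxy group) and the carboxyl of ring B (as ruthenium carboxylate or, where TFAA has acylated it, through the carbonyl of the acyl trifluoroacetate); trifluoroacetate-assisted removal of the ortho proton then gives a five-membered ruthenacycle on each ring, PhI(OCOCF3)2 oxidises it to tetravalent ruthenium, and C–O reductive elimination releases the aryl trifluoroacetate and returns divalent ruthenium. No ring is closed and no stereocentre is formed; the step makes only the C2–O bonds of ring A and ring B of 11. On each ring the site is fixed by the substrate, because the other ortho position of the directing carbonyl carries the pentyl chain and only one C–H can enter a five-membered metallacycle. The main competing sites are C3 and C5 of ring B, which the ester carbonyl could reach through a six-membered ruthenacycle; the smaller chelate, the pentyl group beside C3 and the known preference of [RuCl2(p-cymene)]2 for the acyl ring of N-aryl benzamides (where Pd(OAc)2 goes to the N-aryl ring) argue for the acyl side. The ring A site is meta to the methoxy group, so it is not the position an undirected electrophile would choose, and the new oxygens stay acylated as in 10, so no free phenol meets the oxidant. Water at room temperature then hydrolyses the two aryl trifluoroacetates, and any acyl trifluoroacetate at the carboxyl, without touching the depside ester.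

## Compound list

1 | methyl 2-bromo-4-methoxybenzoate | COC(=O)c1ccc(OC)cc1Br | starting material
2 | pentylboronic acid | CCCCCB(O)O | starting material
3 | methyl 4-methoxy-2-pentylbenzoate | CCCCCc1cc(OC)ccc1C(=O)OC | intermediate
4 | 4-methoxy-2-pentylbenzoic acid | CCCCCc1cc(OC)ccc1C(=O)O | intermediate
5 | 4-hydroxy-2-pentylbenzoic acid | CCCCCc1cc(O)ccc1C(=O)O | intermediate
6 | benzyl bromide | BrCc1ccccc1 | starting material
7 | benzyl 4-hydroxy-2-pentylbenzoate | CCCCCc1cc(O)ccc1C(=O)OCc1ccccc1 | intermediate
8 | benzyl 4-[(4-methoxy-2-pentylbenzoyl)oxy]-2-pentylbenzoate | CCCCCc1cc(OC(=O)c2ccc(OC)cc2CCCCC)ccc1C(=O)OCc1ccccc1 | intermediate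
9 | 4-[(4-methoxy-2-pentylbenzoyl)oxy]-2-pentylbenzoic acid | CCCCCc1cc(OC(=O)c2ccc(OC)cc2CCCCC)ccc1C(=O)O | intermediate
10 | 4-{[4-methoxy-2-pentyl-6-(trifluoroacetoxy)benzoyl]oxy}-2-pentyl-6-(trifluoroacetoxy)benzoic acid | CCCCCc1cc(OC(=O)c2c(OC(=O)C(F)(F)F)cc(OC)cc2CCCCC)cc(OC(=O)C(F)(F)F)c1C(=O)O | intermediate
11 | perlatolic acid, 2-hydroxy-4-[(2-hydroxy-4-methoxy-6-pentylbenzoyl)oxy]-6-pentylbenzoic acid | CCCCCc1cc(OC(=O)c2c(O)cc(OC)cc2CCCCC)cc(O)c1C(=O)O | target

## Step count and least certain steps

Total step count: 7. Longest linear sequence: 7 steps (1 → 3 → 4 → 5 → 7 → 8 → 9 → 11); acid 4 serves both halves, so every step lies on this line.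

Step 7 (key step, proposed new method). The most likely failure is that the two oxygenations run at very different rates. In the presence of the anhydride the ring B carboxyl is largely an acyl trifluoroacetate, a weaker donor than the ring A ester carbonyl, so the reaction may stall after ring A is oxygenated. Forcing it with more oxidant and heat invites four side processes:
- undirected electrophilic oxidation of ring A next to the methoxy group;
- oxygenation of ring B at C5 through the six-membered chelate;
- oxidative lactonisation at the benzylic CH2 of the ring B pentyl chain;
- acidolysis of the depside ester.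

The fallback for step 7 uses known chemistry, sets out from 3 and returns at 11. It moves the oxygenation to the stage of a single benzoate ester and then assembles the depside in the classical protected way. Ester-directed ortho-hydroxylation of 3 ([RuCl2(p-cymene)]2, K2S2O8, TFA/TFAA, 80 °C) should give in the flask methyl 4-methoxy-2-pentyl-6-(trifluoroacetoxy)benzoate F1, and aqueous work-up would hydrolyse F1 to methyl 2-hydroxy-4-methoxy-6-pentylbenzoate F2. One portion of F2 would be O-benzylated (benzyl bromide 6, K2CO3, DMF) to methyl 2-(benzyloxy)-4-methoxy-6-pentylbenzoate F3, and F3 would be saponified (KOH, DMSO/H2O, 80 °C; then aq. HCl) to 2-(benzyloxy)-4-methoxy-6-pentylbenzoic acid F4. The other portion of F2 would be demethylated (BBr3, CH2Cl2) to methyl 2,4-dihydroxy-6-pentylbenzoate F5. Ester F5 would be saponified under mild conditions (aq. KOH, MeOH, 40 °C under N2; acidified cold to limit decarboxylation) to 2,4-dihydroxy-6-pentylbenzoic acid F6, and F6 would be benzylated at the carboxyl (benzyl bromide 6, KHCO3, DMF) to benzyl 2,4-dihydroxy-6-pentylbenzoate F7. Carbodiimide coupling (DCC, DMAP, CH2Cl2) of F4 with the 4-hydroxyl of F7, whose 2-hydroxyl is hydrogen-bonded and hindered, should give benzyl 4-{[2-(benzyloxy)-4-methoxy-6-pentylbenzoyl]oxy}-2-hydroxy-6-pentylbenzoate F8. Hydrogenolysis of both benzyl groups of F8 (H2, Pd/C, EtOAc) then gives 11.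

Step 1. β-Hydride elimination from the pentylpalladium intermediate and protodeboronation of 2 may compete, so that the bromide is reduced or recovered instead of alkylated. The fallback sets out from 1 and returns at 3. Sonogashira coupling of 1 with pent-1-yne (PdCl2(PPh3)2, CuI, Et3N, 60 °C) should give methyl 4-methoxy-2-(pent-1-yn-1-yl)benzoate F9, in which the chain has entered through an sp carbon that cannot undergo β-hydride elimination. Hydrogenation of the triple bond of F9 (H2, Pd/C, EtOAc) then gives 3.

Step 5. Acyl transfer from the activated ortho-substituted acid may be slow, so that rearrangement of the activated acid to an unreactive N-acylurea competes with esterification. The fallback sets out from 4 and returns at 8. Acid 4 is converted with oxalyl chloride and catalytic DMF in CH2Cl2 into 4-methoxy-2-pentylbenzoyl chloride F10, and F10 is added to 7 with Et3N and DMAP in CH2Cl2 to give 8.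

Step 3. The carboxyl may tie up the boron reagent and make the mixture heterogeneous, so that ether cleavage stays incomplete. The fallback sets out from 3 and returns at 5. The neutral, soluble ester 3 is demethylated (BBr3, CH2Cl2, −78 to 0 °C) to methyl 4-hydroxy-2-pentylbenzoate F11, and F11 is then saponified (NaOH, MeOH/H2O, 65 °C; aq. HCl) to 5.

## Further compounds

F1 | step 7 | methyl 4-methoxy-2-pentyl-6-(trifluoroacetoxy)benzoate | CCCCCc1cc(OC)cc(OC(=O)C(F)(F)F)c1C(=O)OC
F2 | step 7 | methyl 2-hydroxy-4-methoxy-6-pentylbenzoate | CCCCCc1cc(OC)cc(O)c1C(=O)OC
F3 | step 7 | methyl 2-(benzyloxy)-4-methoxy-6-pentylbenzoate | CCCCCc1cc(OC)cc(OCc2ccccc2)c1C(=O)OC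
F4 | step 7 | 2-(benzyloxy)-4-methoxy-6-pentylbenzoic acid | CCCCCc1cc(OC)cc(OCc2ccccc2)c1C(=O)O
F5 | step 7 | methyl 2,4-dihydroxy-6-pentylbenzoate | CCCCCc1cc(O)cc(O)c1C(=O)OC
F6 | step 7 | 2,4-dihydroxy-6-pentylbenzoic acid | CCCCCc1cc(O)cc(O)c1C(=O)O
F7 | step 7 | benzyl 2,4-dihydroxy-6-pentylbenzoate | CCCCCc1cc(O)cc(O)c1C(=O)OCc1ccccc1
F8 | step 7 | benzyl 4-{[2-(benzyloxy)-4-methoxy-6-pentylbenzoyl]oxy}-2-hydroxy-6-pentylbenzoate | CCCCCc1cc(OC(=O)c2c(OCc3ccccc3)cc(OC)cc2CCCCC)cc(O)c1C(=O)OCc1ccccc1
F9 | step 1 | methyl 4-methoxy-2-(pent-1-yn-1-yl)benzoate | CCCC#Cc1cc(OC)ccc1C(=O)OC
F10 | step 5 | 4-methoxy-2-pentylbenzoyl chloride | CCCCCc1cc(OC)ccc1C(=O)Cl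
F11 | step 3 | methyl 4-hydroxy-2-pentylbenzoate | CCCCCc1cc(O)ccc1C(=O)OC
A1 | alternative 1 | benzyl 2,4-dioxo-6-pentylcyclohexane-1-carboxylate (racemic, trans isomer drawn) | O=C1CC(=O)[C@H](C(=O)OCc2ccccc2)[C@@H](CCCCC)C1
A2 | alternative 1 | dibenzyl malonate | O=C(CC(=O)OCc1ccccc1)OCc1ccccc1
A3 | alternative 1 | (E)-non-3-en-2-one | CC(=O)/C=C/CCCCC
A4 | alternative 1 | benzyl 2,4-dihydroxy-6-pentylbenzoate | CCCCCc1cc(O)cc(O)c1C(=O)OCc1ccccc1
A5 | alternative 2 | benzyl 4-[(2,4-dihydroxy-6-pentylbenzoyl)oxy]-2-hydroxy-6-pentylbenzoate | CCCCCc1cc(OC(=O)c2c(O)cc(O)cc2CCCCC)cc(O)c1C(=O)OCc1ccccc1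
A6 | alternative 2 | benzyl 2-hydroxy-6-pentyl-4-[(3,5,7-trioxododecanoyl)oxy]benzoate | CCCCCC(=O)CC(=O)CC(=O)CC(=O)Oc1cc(O)c(C(=O)OCc2ccccc2)c(CCCCC)c1
A7 | alternative 3 | benzyl 4-[(2,4-dimethoxy-6-pentylbenzoyl)oxy]-2-hydroxy-6-pentylbenzoate | CCCCCc1cc(OC(=O)c2c(OC)cc(OC)cc2CCCCC)cc(O)c1C(=O)OCc1ccccc1
A8 | alternative 3 | 2-iodo-1,5-dimethoxy-3-pentylbenzene | CCCCCc1cc(OC)cc(OC)c1I
A9 | alternative 3 | carbon monoxide | [C-]#[O+]
A10 | alternative 1 | sodium benzyloxide | [Na+].[O-]Cc1ccccc1
A11 | alternative 2 | triethylamine | CCN(CC)CC
A12 | alternative 3 | palladium diacetate | CC(=O)[O-].CC(=O)[O-].[Pd+2]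
A13 | alternative 3 | Xantphos, 4,5-bis(diphenylphosphino)-9,9-dimethylxanthene | CC1(C)c2cccc(P(c3ccccc3)c3ccccc3)c2Oc2c(P(c3ccccc3)c3ccccc3)cccc21
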